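**Retrosynthetic overview**
- Both 5-7-5 guaianolide tricycles, with all eight ring stereocentres (C1, C5, C6, C7 in each half), are bought intact as dehydrocostus lactone (1); no monomer ring is built.
- 1 ⇒ common 3α-allylic alcohol 2, which diverges to the acceptor enone 3 and, via directed epoxide 4 and epoxy ketone 5, to the β-iodo-α-ketol radical precursor 6.
- Key disconnections of the target (7): C15–C15′ (visible-light radical Giese bond between C15′ of 6 and the enone CH2 of 3) and C4–C3′ (intramolecular aldol).
- Ring order: only the central spiro-fused cyclopentane (C4–C15–C15′–C4′–C3′) is formed, in the last step. C4′ is set by the directed epoxidation; C3′ and C4 by the cis-ring-fusion/convex-face aldol.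

Assumption: dehydrocostus lactone (a major crystalline constituent of costus root oil, sold as the pure compound) is the purchasable chiral starting material. Guaianolide numbering is used; primes mark the diol-bearing half; α is the face carrying H-1/H-5.

**Step 1**
Reactants: 1, dehydrocostus lactone
Product: 2, isozaluzanin C (3α-hydroxy-dehydrocostus lactone)
Conditions: SeO2 (0.5 equiv), t-BuOOH (2 equiv), CH2Cl2, 0 °C → rt
Reagents that add atoms: SeO2, O=[Se]=O (delivers the hydroxyl O); t-BuOOH, CC(C)(C)OO (re-oxidises Se)
Why: Sharpless catalytic SeO2 allylic oxidation (ene, then [2,3]-shift) of the Δ4(15) methylene at the ring CH2 (C3); oxygen is delivered on the convex α-face, cis to H-1/H-5, which gives the 3α-alcohol, and the transformation is known on this substrate. The minor 3β-epimer and any over-oxidised enone are pooled into the stream for 3.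

**Step 2**
Reactants: 2, isozaluzanin C
Product: 3, dehydrozaluzanin C (3-oxo-dehydrocostus lactone)
Conditions: Dess–Martin periodinane, NaHCO3, CH2Cl2, 0 °C; keep as a cold stock solution
Reagents that add atoms: none
Why: Dess–Martin oxidation of the allylic alcohol under neutral conditions leaves the exo-methylenes and the α-methylene lactone untouched and creates no stereocentre. The neat enone self-dimerises, so it is stored in solution.

**Step 3**
Reactants: 2, isozaluzanin C
Product: 4, 3α-hydroxy-4α,15-epoxyguaia-10(14),11(13)-dien-12,6α-olide (spiro-oxirane at C4, oxirane O on the α-face cis to 3-OH, CH2 on the β-face)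
Conditions: VO(acac)2 (3 mol%), t-BuOOH (1.3 equiv, decane), CH2Cl2, 0 °C → rt
Reagents that add atoms: t-BuOOH, CC(C)(C)OO (epoxide O)
Why: Sharpless hydroxyl-directed vanadium epoxidation touches only the allylic-alcohol alkene, not Δ10(14) or the electron-poor Δ11(13), and delivers O syn to the 3α-OH. This sets C4 with C–O α and C15 β, the configuration of C4′ in the target.

**Step 4**
Reactants: 4, epoxy alcohol
Product: 5, 4α,15-epoxy-3-oxoguaia-10(14),11(13)-dien-12,6α-olide (α,β-epoxy ketone)
Conditions: Dess–Martin periodinane, NaHCO3, CH2Cl2, 0 °C → rt
Reagents that add atoms: none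
Why: Buffered Dess–Martin oxidation of the secondary alcohol keeps the spiro-epoxide and does not touch the C4 stereocentre.

**Step 5**
Reactants: 5, epoxy ketone; 3, dehydrozaluzanin C
Product: 7, ainsliadimer A, via 6, 4α-hydroxy-15-iodo-3-oxoguaia-10(14),11(13)-dien-12,6α-olide, formed in situ and not isolated
Conditions: 5, LiI (1.3 equiv), AcOH (1.3 equiv), MeCN, 0 °C → rt, dark; then i-Pr2NEt (4 equiv), 3 (3 equiv, ≥0.5 M), 4CzIPN (3 mol%), degassed, 456 nm LEDs, 15 °C; then DBU (1 equiv), rt
Reagents that add atoms: none (iodide from LiI is a relay and is lost again; net gain is 2 H from AcOH/ammonium)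
Why: Proposed new method: an iodide-relay photoredox formal [3+2] annulation of an α,β-epoxy ketone with an enone. LiI/AcOH opens the spiro-epoxide by SN2 at the unhindered CH2 (C15′) to give β-iodo-α-ketol 6 with C4′ unchanged (OH α). Under 4CzIPN/i-Pr2NEt/blue light an α-aminoalkyl radical abstracts iodine (XAT), and the primary C15′ radical adds (Giese) to the exocyclic enone CH2 (C15) of 3, forming the C15–C15′ bond. The resulting tertiary α-keto radical is reduced by 4CzIPN•– to the C3–C4 enolate (radical–polar crossover), which, re-formed by DBU if protonated first, closes the five-membered ring by aldol addition to the C3′ ketone. Cis-fusion of the new bicyclo[3.3.0] unit forces C4 onto the β-face of C3′ (3′-OH α, cis to 4′-OH), and C3′ adds to the convex α-face of the enolate, fixing the spiro centre C4. Closest known reactions: XAT-mediated photoredox Giese addition of unactivated alkyl iodides, iodide-co-catalysed in situ iodohydrin formation in reductive epoxide couplings, radical–polar crossover annulations, and the known DBU aldol closure of this same seco-hydroxy-diketone.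

**Compound list**
1 | dehydrocostus lactone | C=C1C(=O)O[C@@H]2[C@@H]3[C@@H](CCC3=C)C(=C)CC[C@@H]12 | starting material
2 | isozaluzanin C (3α-hydroxy-dehydrocostus lactone) | C=C1C(=O)O[C@@H]2[C@@H]3[C@@H](C[C@@H](O)C3=C)C(=C)CC[C@@H]12 | intermediate
3 | dehydrozaluzanin C (3-oxo-dehydrocostus lactone) | C=C1C(=O)O[C@@H]2[C@@H]3[C@@H](CC(=O)C3=C)C(=C)CC[C@@H]12 | intermediate
4 | 3α-hydroxy-4α,15-epoxyguaia-10(14),11(13)-dien-12,6α-olide | C=C1C(=O)O[C@@H]2[C@@H]3[C@@H](C[C@@H](O)[C@]34CO4)C(=C)CC[C@@H]12 | intermediate
5 | 4α,15-epoxy-3-oxoguaia-10(14),11(13)-dien-12,6α-olide | C=C1C(=O)O[C@@H]2[C@@H]3[C@@H](CC(=O)[C@]34CO4)C(=C)CC[C@@H]12 | intermediate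
6 | 4α-hydroxy-15-iodo-3-oxoguaia-10(14),11(13)-dien-12,6α-olide | C=C1C(=O)O[C@@H]2[C@@H]3[C@@H](CC(=O)[C@]3(O)CI)C(=C)CC[C@@H]12 | intermediate (in situ, not isolated)
7 | ainsliadimer A | C=C1C(=O)O[C@@H]2[C@@H]3[C@@H](C[C@@]4(O)[C@]3(O)CC[C@]43C(=O)C[C@H]4C(=C)CC[C@H]5C(=C)C(=O)O[C@@H]5[C@H]43)C(=C)CC[C@@H]12 | target

**Totals**
Total steps: 5. Longest linear sequence: 4 (1 → 2 → 4 → 5 → 7).

**Three steps most likely to fail**
1. Step 5 (proposed new step).
   - Risks: the C15′ radical may add to the α-methylene lactones instead of the enone; I estimate only about 3–5:1 per site in favour of the enone, which is why 3 is used in excess at high concentration. The β-keto radical may also undergo Dowd–Beckwith 1,2-acyl shift or cyclise onto Δ10′(14′) before it is trapped.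
   - Fallback (known chemistry): drop the radical coupling and use 3 alone. Concentrate it with an achiral hydrogen-bond donor (neat, about 50 °C) to the homo-hetero-Diels–Alder spiro-dihydropyran dimer, hydrolyse the cyclic enol ether with aqueous acid to the C4′-hydroxy diketone, then close with DBU aldol to 7.
2. Step 1.
   - Risks: moderate yield, competing oxidation at C9/C5, over-oxidation.
   - Fallback: abandon C–H oxidation and reach the C3-oxygenated guaianolides 2/3 from α-santonin by the established photochemical dienone rearrangement to isophotosantonic lactone and subsequent functional-group adjustment (longer, well precedented).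
3. Step 3.
   - Risks: vanadium-mediated oxidation of the alcohol to the enone; lability of the spiro-epoxy alcohol on isolation.
   - Fallback: skip the alcohol-directed route and epoxidise enone 3 directly by nucleophilic (Weitz–Scheffer) epoxidation with t-BuOOH/DBU, relying on convex α-face closure and the higher electrophilicity of the ketone enone over the lactone methylene, to give 5 in one step.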